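**Assumption:** the stereocentre in the target SMILES is (S). (S)-3-(4-Hydroxyphenyl)lactic acid is taken as a commercial chiral-pool material (it is also made in one step from L-tyrosine with NaNO2/H2SO4, with retention).

## Retrosynthetic overview

1. Target ⇒ tris-MOM ether 11; only three phenolic MOM groups are removed at the end, and the α-OH never carries a permanent protecting group.
2. Key disconnection, aryl–C(=O) bond: aryl-metal from bromide 6 plus (S)-dioxolanone 10, the acetonide of (S)-4-hydroxyphenyllactic acid. The acetonide is both the acyl activating group and a traceless α-OH mask; the stereocentre is bought, not made.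
3. Bromide 6 ⇐ 2,4,6-tribromoresorcinol: MOM protection, then two successive Br/Li exchange–prenylations (first the Br between the two oxygens, then one of two symmetry-equivalent Br). The third Br is the acylation handle.
4. Rings: both benzene rings are purchased. The only ring formed is the temporary dioxolanone (step 4), which is opened again in step 6.

## Route

**Step 1**
Reactants: 1, 2,4,6-tribromoresorcinol; 2, chloromethyl methyl ether (MOMCl)
Product: 3, 1,3,5-tribromo-2,4-bis(methoxymethoxy)benzene
Conditions: NaH (2.4 equiv), MOMCl (2.6 equiv), DMF, 0 °C → rt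
Reagents that add atoms: MOMCl, COCCl
Why: Williamson-type O-alkylation (MOM protection) of the two acidic bromophenols; MOM is inert to organolithiums and chelates/stabilises an ortho-lithium.

**Step 2**
Reactants: 3, 1,3,5-tribromo-2,4-bis(methoxymethoxy)benzene; 4, prenyl bromide (1-bromo-3-methylbut-2-ene)
Product: 5, 1,5-dibromo-2,4-bis(methoxymethoxy)-3-(3-methylbut-2-en-1-yl)benzene
Conditions: n-BuLi (1.0 equiv), THF, −78 °C, 20 min; CuBr·SMe2 (0.2 equiv), prenyl bromide (1.3 equiv), −78 → 0 °C
Reagents that add atoms: prenyl bromide, CC(C)=CCBr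
Why: Regioselective bromine–lithium exchange at the Br flanked by two OMOM groups (the most stabilised, doubly chelated aryllithium), then Cu-catalysed SN2 allylation; α-attack gives the linear prenyl group because γ-attack would have to form a quaternary centre.

**Step 3**
Reactants: 5, 1,5-dibromo-2,4-bis(methoxymethoxy)-3-prenylbenzene; 4, prenyl bromide
Product: 6, 1-bromo-2,4-bis(methoxymethoxy)-3,5-bis(3-methylbut-2-en-1-yl)benzene
Conditions: n-BuLi (1.0 equiv), THF, −78 °C, 15 min; CuBr·SMe2 (0.2 equiv), prenyl bromide (1.3 equiv), −78 → 0 °C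
Reagents that add atoms: prenyl bromide, CC(C)=CCBr
Why: Second bromine–lithium exchange/allylation; the two bromines are symmetry-equivalent so mono-exchange gives one product, a second exchange on the aryl anion is disfavoured, and exchange at −78 °C is far faster than deprotonation of the allylic/benzylic CH2.

**Step 4**
Reactants: 7, (S)-2-hydroxy-3-(4-hydroxyphenyl)propanoic acid; 8, 2,2-dimethoxypropane
Product: 9, (S)-5-(4-hydroxybenzyl)-2,2-dimethyl-1,3-dioxolan-4-one
Conditions: Me2C(OMe)2 (5 equiv), PPTS (10 mol %), CHCl3, reflux (4 Å MS to remove MeOH)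
Reagents that add atoms: 2,2-dimethoxypropane, COC(C)(C)OC
Why: Acid-catalysed transketalisation of the α-hydroxy acid to its acetonide (dioxolanone), which masks the α-OH and activates the carboxyl in one operation; no bond to the stereocentre is broken, so (S) is retained.

**Step 5**
Reactants: 9, (S)-5-(4-hydroxybenzyl)-2,2-dimethyl-1,3-dioxolan-4-one; 2, MOMCl
Product: 10, (S)-5-[4-(methoxymethoxy)benzyl]-2,2-dimethyl-1,3-dioxolan-4-one
Conditions: MOMCl (1.3 equiv), i-Pr2NEt (1.6 equiv), CH2Cl2, 0 °C → rt
Reagents that add atoms: MOMCl, COCCl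
Why: MOM protection of the phenol removes the only acidic proton; the hindered amine base is non-nucleophilic and far too weak to enolise or open the dioxolanone, so the stereocentre is untouched.

**Step 6 (key step)**
Reactants: 6, 1-bromo-2,4-bis(methoxymethoxy)-3,5-diprenylbenzene (1.15 equiv); 10, (S)-5-[4-(methoxymethoxy)benzyl]-2,2-dimethyl-1,3-dioxolan-4-one (1.0 equiv)
Product: 11, (S)-1-[2,4-bis(methoxymethoxy)-3,5-bis(3-methylbut-2-en-1-yl)phenyl]-2-hydroxy-3-[4-(methoxymethoxy)phenyl]propan-1-one
Conditions: 6, n-BuLi (1.15 equiv), THF, −78 °C, 20 min; MgBr2·OEt2 (1.3 equiv), −78 → −40 °C; 10, −40 → 0 °C; aq NH4Cl, then AcOH/THF/H2O, rt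
Reagents that add atoms: none (both fragments are the reactants; acetone is lost)
Why: Br–Li exchange and transmetalation give a weakly basic aryl Grignard that mono-adds to the activated dioxolanone carbonyl (acyl substitution on a 1,3-dioxolan-4-one, analogous to aryl-metal additions to lactones that stop at the lactol). The magnesium hemiketalate survives until work-up and then expels acetone to unveil the free α-hydroxy ketone, with the (S) stereocentre carried intact from the chiral pool.

**Step 7**
Reactants: 11, tris-MOM α-hydroxy ketone
Product: 12, Lespeflorin C6, (S)-1-[2,4-dihydroxy-3,5-bis(3-methylbut-2-en-1-yl)phenyl]-2-hydroxy-3-(4-hydroxyphenyl)propan-1-one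
Conditions: 3 M aq HCl/MeOH (1:4), 40 °C, 1–2 h (monitored; NaHCO3 quench)
Reagents that add atoms: none
Why: Acid-catalysed acetal methanolysis of three phenolic MOM ethers (the fastest MOM class to cleave, so conditions stay mild). Dilute HCl at 40 °C is intended to be too weak to protonate the prenyl alkenes (chroman formation) or enolise the α-ketol, so the (S) centre should be retained.

## Compound list

1 | 2,4,6-tribromoresorcinol | Oc1c(Br)cc(Br)c(O)c1Br | starting material
2 | chloromethyl methyl ether (MOMCl) | COCCl | starting material (reagent)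
3 | 1,3,5-tribromo-2,4-bis(methoxymethoxy)benzene | COCOc1c(Br)cc(Br)c(OCOC)c1Br | intermediate
4 | prenyl bromide (1-bromo-3-methylbut-2-ene) | CC(C)=CCBr | starting material (reagent)
5 | 1,5-dibromo-2,4-bis(methoxymethoxy)-3-(3-methylbut-2-en-1-yl)benzene | COCOc1c(Br)cc(Br)c(OCOC)c1CC=C(C)C | intermediate
6 | 1-bromo-2,4-bis(methoxymethoxy)-3,5-bis(3-methylbut-2-en-1-yl)benzene | COCOc1c(Br)cc(CC=C(C)C)c(OCOC)c1CC=C(C)C | intermediate
7 | (S)-2-hydroxy-3-(4-hydroxyphenyl)propanoic acid | OC(=O)[C@@H](O)Cc1ccc(O)cc1 | starting material
8 | 2,2-dimethoxypropane | COC(C)(C)OC | starting material (reagent)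
9 | (S)-5-(4-hydroxybenzyl)-2,2-dimethyl-1,3-dioxolan-4-one | CC1(C)O[C@@H](Cc2ccc(O)cc2)C(=O)O1 | intermediate
10 | (S)-5-[4-(methoxymethoxy)benzyl]-2,2-dimethyl-1,3-dioxolan-4-one | CC1(C)O[C@@H](Cc2ccc(OCOC)cc2)C(=O)O1 | intermediate
11 | (S)-1-[2,4-bis(methoxymethoxy)-3,5-diprenylphenyl]-2-hydroxy-3-[4-(methoxymethoxy)phenyl]propan-1-one | CC(C)=CCc1cc(C(=O)[C@@H](O)Cc2ccc(OCOC)cc2)c(OCOC)c(CC=C(C)C)c1OCOC | intermediate
12 | Lespeflorin C6 | CC(C)=CCc1cc(C(=O)[C@@H](O)Cc2ccc(O)cc2)c(O)c(CC=C(C)C)c1O | target

## Summary

Total steps: 7.
Longest linear sequence: 5 (steps 1 → 2 → 3 → 6 → 7); the chiral branch is steps 4 → 5 → 6 → 7.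

Three steps most likely to fail, with fallbacks:

1. **Step 6 (aryl-metal + dioxolanone).** Risks: over-addition after premature collapse of the hemiketalate, or competing enolisation of 10 that erodes yield or ee. Fallback: switch from polar addition to a Pd-catalysed Fukuyama acyl coupling. Transmetalate the same aryllithium to ArZnCl and couple it with the S-ethyl thioester of (S)-HPLA carrying an O-TES α-hydroxyl and an O-MOM phenol. This is non-basic, cannot over-add, and the TES group falls off in step 7.

2. **Step 2 (site-selective Br/Li exchange on the tribromide).** Risks: exchange at a flanking Br, or halogen scrambling through deprotonation of the C–H between two bromines. Fallback: make the selectivity halogen-based instead of electronic. Iodinate commercial 4,6-dibromoresorcinol at C2, protect as the bis-MOM ether, and run a chemoselective I/Mg exchange (i-PrMgCl·LiCl, I ≫ Br) before Cu-catalysed prenylation, converging on 5.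

3. **Step 7 (acidic MOM removal next to two o-prenyl phenols).** Risks: acid-catalysed cyclisation to 2,2-dimethylchromans, or partial racemisation. Fallback: a non-Brønsted two-stage unmasking. Use TESOTf/2,2′-bipyridyl to convert ArO-MOM into ArO-TES, then buffered fluoride (HF·pyridine or TBAF/AcOH) to release the phenols and the α-OH.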